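The vessel held the partner, and I fed the substrate into it at a steady rate.

in all of them: substrate 0.10 M (fed, over 3.0 min)

| run | partner | remark | time |
|---|---|---|---|
| summer | 0.62 equiv | run made earlier; the fed solution adds 0.20 times the starting volume |  |
| noon | 6.1 equiv | run made earlier; the fed solution adds 0.20 times the starting volume |  |
| south-west | 0.500 equiv | the fed solution adds 0.20 times the starting volume | 3.0 min |
| north-west | 0.800 equiv | the fed solution adds 0.20 times the starting volume | 3.0 min |
| north-east | 4.00 equiv | the fed solution adds 0.20 times the starting volume | 3.0 min |

- summer (time / s: bis adduct / %, first product / %): 10.0: 0, 0; 15.0: 0.1, 0.2; 25.0: 0, 0.7; 50.0: 0.1, 2.2; 90.0: 1.7, 4.2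
- noon (time / s: bis adduct / %, first product / %): 20.0: 1.4, 1.6; 40.0: 7.1, 3.4; 50.0: 11.2, 4.0; 80.0: 24.9, 5.5; 90.0: 29.7, 6.1

(each reading ± 0.3 percentage points)

1. amount of bis adduct at the end, in percent of the substrate charged, for each flask in turn (south-west, north-west, north-east)

- charges are per starting volume, the dose included; the dosed solution carries all of it
- the numbers in the tables scatter with a standard deviation of 0.3 percentage points
- steps under discussion: substrate + partner -> first product; substrate + partner -> other mono adduct; partner + first product -> bis adduct; partner + other mono adduct -> bis adduct; partner <-> dormant form
- percentages count the whole charge, also what has not yet gone in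

I reckoned north-east by hand.

1. In noon at 90.0 s, 50.0% of the charge had gone in, and the readings of bis adduct and first product left 14.2% unseen.

2. I used the symmetric case as the zero of the scale: other mono adduct equal to first product. That left 8.10% as substrate.

3. A steady level equals the feed rate times the lifetime, so the pseudo-first-order substrate lifetime, the mean wait of a fed molecule before its first addition, read 14.6 s in noon, shorter than the time elapsed.

4. The gain of bis adduct from 50.0 s to 90.0 s, set against both mono adducts, gave a mono lifetime of 21.8 s.

5. I scaled both lifetimes inversely with partner. At full north-east charge, substrate came to 12.4%, the mono adducts to 18.5% and bis adduct to 69.1%, which left 60.8% of the partner.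

6. Partner left was the weak link. Repeating the sum at that figure left 67.8%, so I took the mean, 64.3%. My sum for north-east then stood at bis adduct of 52.0%. For north-west and south-west, the same scaling at full charge gave lifetimes of 111 s and 178 s against a dosing time of 3.0 min, and I drew no standing level from them.

The forecast gave 3.8%, 9.5% and 56%, with “a lifetime of about 26 s” where mine read 14.6 s. My north-east figure stood lower than its figure.

The flasks gave 4.28%, 9.30% and 59.9%.

    substrate + partner → first product (k = 0.0570 /M/s)
    substrate + partner → other mono adduct (k = 0.0620 /M/s)
    partner + first product → bis adduct (k = 0.0950 /M/s)
    partner + other mono adduct → bis adduct (k = 0.130 /M/s)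
    partner ⇌ dormant form (K = 0.120, k = 0.0920 /s)

In north-east, substrate stood at 15.0% at 1.50 min and 20.8% at 3.00 min, while bis adduct rose from 21.9% to 59.9%. By 30.0 min, substrate, first product and other mono adduct read 0%, 0% and 0%, and bis adduct 100%, with partner at 44.6%. The carried lifetime, scaled to north-east's charge and its 58% of partner at the end, gives a level of 21.2% beside the simulated 21%. In north-west, at its 41% of partner at the end, the same scaling gives a lifetime of 272 s, longer than the dosing time, and substrate stood at 66%.

Readings and results are simulated for an exercise.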